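Arthonioic acid is disconnected at the depside ester into two resorcylate halves that share one carbon skeleton. In ring A, the contiguous carbons C6 (2-oxoheptyl), C1 (carboxyl), C2 (oxygen) and C3 (hydrogen) are already present as C6, C5, C4 and C3 of a 4-benzyloxy-2-pyrone-5-carboxylate carrying the ketal-masked side chain. Cycloaddition of a ketene dibenzyl acetal across pyrone C3 and C6 supplies ring A carbons C4 (oxygen) and C5; loss of carbon dioxide and benzyl alcohol then aromatises the adduct, so one operation fixes all five substituents. The benzoate obtained serves both halves: ring B arises from it by debenzylation, benzyl ester formation and O-methylation after coupling.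

Key step: step 8

Remark on the chemistry: each benzene ring is numbered from C1 (the carboxyl-bearing carbon) to C6 (the side-chain carbon), so that ring B carries the methoxy group at C2 and the depside oxygen at C4. The pyrone is numbered O1, C2 (lactone carbonyl) to C6, and its atoms are always called pyrone atoms. The target and all isolated compounds are achiral; only the transient bicyclic lactone of the key step is chiral and forms as a racemate. The benzoic acid from step 9 is divided between steps 10 and 12.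

Step 1
Reactants: 1 methyl 3-oxooctanoate
Product: 2 methyl 2-(2-pentyl-1,3-dioxolan-2-yl)acetate
Conditions: HOCH2CH2OH (3 equiv), pTsOH·H2O (cat.), toluene, reflux, Dean–Stark
Reagents that add atoms: ethylene glycol, OCCO
Why: Acid-catalysed ketalisation of the ketone carbonyl of a β-keto ester, driven to the dioxolane by azeotropic removal of water.

Step 2
Reactants: 2 methyl 2-(2-pentyl-1,3-dioxolan-2-yl)acetate
Product: 3 2-(2-pentyl-1,3-dioxolan-2-yl)acetic acid
Conditions: LiOH·H2O, THF/MeOH/H2O, rt; then cold 1 M HCl to pH 4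
Reagents that add atoms: lithium hydroxide, [Li+].[OH-]
Why: Saponification of an unhindered methyl ester; the dioxolane is inert to hydroxide, blocks the decarboxylation a free β-keto acid would undergo, and should survive brief cold acidification.

Step 3
Reactants: 3 2-(2-pentyl-1,3-dioxolan-2-yl)acetic acid; 4 dimethyl 3-oxoglutarate
Product: 6 dimethyl 3-oxo-2-[2-(2-pentyl-1,3-dioxolan-2-yl)acetyl]pentanedioate, via acyl imidazolide 5 (not isolated)
Conditions: CDI, THF, rt; then 4, MgCl2, Et3N, MeCN, 0 °C to rt; cold aq. citric acid work-up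
Reagents that add atoms: none
Why: C-acylation of the magnesium enolate of a 1,3-dicarbonyl compound with an acyl imidazolide, in which chelation directs attack to carbon and the more acidic tricarbonyl product is held as its chelate, so that acylation should stop after one acyl group.

Step 4
Reactants: 6 dimethyl 3-oxo-2-[2-(2-pentyl-1,3-dioxolan-2-yl)acetyl]pentanedioate
Product: 7 methyl 4-hydroxy-2-oxo-6-[(2-pentyl-1,3-dioxolan-2-yl)methyl]-2H-pyran-5-carboxylate
Conditions: DBU, toluene, 80 °C; cold aq. citric acid work-up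
Reagents that add atoms: none
Why: Base-mediated lactonisation in which the enol oxygen of the side-chain ketone adds to the remote ester and expels methanol (the only six-membered closure open to 6), followed by enolisation to the 4-hydroxy-2-pyrone, the known ring closure of 2-acyl-3-oxoglutarates.

Step 5
Reactants: 7 methyl 4-hydroxy-2-oxo-6-[(2-pentyl-1,3-dioxolan-2-yl)methyl]-2H-pyran-5-carboxylate; 8 benzyl alcohol
Product: 9 methyl 4-(benzyloxy)-2-oxo-6-[(2-pentyl-1,3-dioxolan-2-yl)methyl]-2H-pyran-5-carboxylate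
Conditions: PPh3, DIAD, THF, 0 °C to rt
Reagents that add atoms: none
Why: Mitsunobu etherification of a vinylogous carboxylic acid, which should alkylate the oxygen on pyrone C4 under neutral conditions and avoid the benzylation at pyrone C3 that benzyl halide and base can cause.

Step 6
Reactants: 10 2-bromo-1,1-diethoxyethane; 8 benzyl alcohol
Product: 11 2-bromo-1,1-bis(benzyloxy)ethane
Conditions: 8 (2.2 equiv), pTsOH·H2O (cat.), 90–110 °C, ethanol distilled off; K2CO3 quench
Reagents that add atoms: none
Why: Acid-catalysed transacetalisation, pulled to the dibenzyl acetal by continuous removal of the more volatile ethanol, with the primary bromide inert.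

Step 7
Reactants: 11 2-bromo-1,1-bis(benzyloxy)ethane
Product: 12 1,1-bis(benzyloxy)ethene
Conditions: KOtBu, THF, 0 °C to rt; filtered, concentrated cold, used at once
Reagents that add atoms: none
Why: E2 dehydrobromination of a 2-bromo acetal with a bulky alkoxide, the standard ketene acetal synthesis, with the acid- and heat-sensitive product kept basic and not distilled hot.

Step 8
Reactants: 9 methyl 4-(benzyloxy)-2-oxo-6-[(2-pentyl-1,3-dioxolan-2-yl)methyl]-2H-pyran-5-carboxylate; 12 1,1-bis(benzyloxy)ethene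
Product: 15 methyl 2,4-bis(benzyloxy)-6-[(2-pentyl-1,3-dioxolan-2-yl)methyl]benzoate, via bicyclic lactone 13 (not isolated), via cyclohexadiene 14 (not isolated)
Conditions: 12 (3 equiv), toluene, 110 °C, sealed tube, base-washed glassware
Reagents that add atoms: none
Why: Inverse-electron-demand Diels–Alder reaction of an electron-poor 2-pyrone with an electron-rich ketene acetal, the known benzoate-forming reaction of 2-pyrone-5-carboxylates: the nucleophilic CH2 of 12 bonds to pyrone C6 and the acetal carbon closes onto pyrone C3 in an asynchronous [4+2] addition to give the 2-oxabicyclo[2.2.2]octenone 13. Retro-[4+2] extrusion of carbon dioxide gives cyclohexadiene 14, and 1,2-elimination of benzyl alcohol across C4–C5 of ring A, driven by aromatisation, should deliver 15. The carbocycle of ring A is closed by intermolecular [4+2] cycloaddition, which forms its C5–C6 and C3–C4 bonds. No stereocentre is set, because the two bridgehead centres of racemic 13 are lost on aromatisation. The selectivity needed is regiochemical (CH2 to pyrone C6, not C3); it is secured by the C5 ester and the lactone, which make pyrone C6 the electrophilic terminus, and by the C4 benzyloxy donor, which raises electron density at pyrone C3. Excess 12 covers its capture by the liberated benzyl alcohol, and heating offsets the deactivation by the C4 donor and the branch at pyrone C6.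

Step 9
Reactants: 15 methyl 2,4-bis(benzyloxy)-6-[(2-pentyl-1,3-dioxolan-2-yl)methyl]benzoate
Product: 16 2,4-bis(benzyloxy)-6-[(2-pentyl-1,3-dioxolan-2-yl)methyl]benzoic acid
Conditions: KOH, DMSO/H2O (4:1), 90 °C; then cold 1 M HCl to pH 4
Reagents that add atoms: potassium hydroxide, [K+].[OH-]
Why: Saponification of a doubly ortho-substituted benzoate with poorly solvated hydroxide in hot aqueous DMSO, conditions to which benzyl ethers and the dioxolane are stable.

Step 10
Reactants: 16 2,4-bis(benzyloxy)-6-[(2-pentyl-1,3-dioxolan-2-yl)methyl]benzoic acid (one portion)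
Product: 17 2,4-dihydroxy-6-[(2-pentyl-1,3-dioxolan-2-yl)methyl]benzoic acid
Conditions: H2 (1 atm), 10% Pd/C, EtOAc, rt; used crude at once
Reagents that add atoms: none
Why: Catalytic hydrogenolysis of the two aryl benzyl ethers, which leaves ketal and carboxyl untouched, the product being kept at room temperature to avoid decarboxylation of the β-resorcylic acid.

Step 11
Reactants: 17 2,4-dihydroxy-6-[(2-pentyl-1,3-dioxolan-2-yl)methyl]benzoic acid
Product: 18 benzyl 2,4-dihydroxy-6-[(2-pentyl-1,3-dioxolan-2-yl)methyl]benzoate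
Conditions: BnBr (1.05 equiv), KHCO3, DMF, rt
Reagents that add atoms: benzyl bromide, BrCc1ccccc1
Why: Chemoselective SN2 alkylation of the carboxylate, since hydrogencarbonate deprotonates the carboxylic acid but not the phenols.

Step 12
Reactants: 16 2,4-bis(benzyloxy)-6-[(2-pentyl-1,3-dioxolan-2-yl)methyl]benzoic acid; 18 benzyl 2,4-dihydroxy-6-[(2-pentyl-1,3-dioxolan-2-yl)methyl]benzoate
Product: 19 benzyl 4-({2,4-bis(benzyloxy)-6-[(2-pentyl-1,3-dioxolan-2-yl)methyl]benzoyl}oxy)-2-hydroxy-6-[(2-pentyl-1,3-dioxolan-2-yl)methyl]benzoate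
Conditions: DCC, DMAP (0.2 equiv), CH2Cl2, 0 °C to rt
Reagents that add atoms: none
Why: Steglich esterification, selective for the C4 hydroxyl of ring B because the C2 hydroxyl is locked in a hydrogen bond to the ortho ester carbonyl, the usual site selectivity of depside couplings; the neutral conditions spare both ketals.

Step 13
Reactants: 19 benzyl 4-({2,4-bis(benzyloxy)-6-[(2-pentyl-1,3-dioxolan-2-yl)methyl]benzoyl}oxy)-2-hydroxy-6-[(2-pentyl-1,3-dioxolan-2-yl)methyl]benzoate
Product: 20 benzyl 4-({2,4-bis(benzyloxy)-6-[(2-pentyl-1,3-dioxolan-2-yl)methyl]benzoyl}oxy)-2-methoxy-6-[(2-pentyl-1,3-dioxolan-2-yl)methyl]benzoate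
Conditions: MeI (5 equiv), K2CO3, dry acetone, 50 °C
Reagents that add atoms: iodomethane, CI
Why: Williamson etherification of the only remaining acidic site (the C2 hydroxyl of ring B), under aprotic carbonate conditions that should leave intact the depside carbonyl, which is shielded by two ortho substituents.

Step 14
Reactants: 20 benzyl 4-({2,4-bis(benzyloxy)-6-[(2-pentyl-1,3-dioxolan-2-yl)methyl]benzoyl}oxy)-2-methoxy-6-[(2-pentyl-1,3-dioxolan-2-yl)methyl]benzoate
Product: 21 benzyl 4-{[2,4-bis(benzyloxy)-6-(2-oxoheptyl)benzoyl]oxy}-2-methoxy-6-(2-oxoheptyl)benzoate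
Conditions: 1 M aq. HCl/THF (1:4), rt
Reagents that add atoms: water, O
Why: Acid-catalysed hydrolysis of the two dialkyl dioxolanes, done while the carboxyl is still a benzyl ester so that enol-lactonisation to an isocoumarin is disfavoured; benzyl ethers and both esters tolerate dilute aqueous acid at room temperature.

Step 15
Reactants: 21 benzyl 4-{[2,4-bis(benzyloxy)-6-(2-oxoheptyl)benzoyl]oxy}-2-methoxy-6-(2-oxoheptyl)benzoate
Product: 22 arthonioic acid, 4-{[2,4-dihydroxy-6-(2-oxoheptyl)benzoyl]oxy}-2-methoxy-6-(2-oxoheptyl)benzoic acid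
Conditions: H2 (1 atm), 10% Pd/C, EtOAc, rt
Reagents that add atoms: none
Why: Hydrogenolysis of the two benzyl ethers and the benzyl ester under neutral conditions, in which aliphatic ketones and the aryl ester are not reduced, should release the target directly.

Compound list
1 | methyl 3-oxooctanoate | CCCCCC(=O)CC(=O)OC | starting material
2 | methyl 2-(2-pentyl-1,3-dioxolan-2-yl)acetate | CCCCCC1(CC(=O)OC)OCCO1 | intermediate
3 | 2-(2-pentyl-1,3-dioxolan-2-yl)acetic acid | CCCCCC1(CC(=O)O)OCCO1 | intermediate
4 | dimethyl 3-oxoglutarate (dimethyl 3-oxopentanedioate) | COC(=O)CC(=O)CC(=O)OC | starting material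
5 | 1-(1H-imidazol-1-yl)-2-(2-pentyl-1,3-dioxolan-2-yl)ethan-1-one (formed in situ) | CCCCCC1(CC(=O)n2ccnc2)OCCO1 | intermediate
6 | dimethyl 3-oxo-2-[2-(2-pentyl-1,3-dioxolan-2-yl)acetyl]pentanedioate (triketo tautomer drawn; methine enolised, no defined configuration) | COC(=O)CC(=O)C(C(=O)OC)C(=O)CC1(CCCCC)OCCO1 | intermediate
7 | methyl 4-hydroxy-2-oxo-6-[(2-pentyl-1,3-dioxolan-2-yl)methyl]-2H-pyran-5-carboxylate | CCCCCC1(CC2=C(C(=O)OC)C(O)=CC(=O)O2)OCCO1 | intermediate
8 | benzyl alcohol | OCc1ccccc1 | starting material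
9 | methyl 4-(benzyloxy)-2-oxo-6-[(2-pentyl-1,3-dioxolan-2-yl)methyl]-2H-pyran-5-carboxylate | CCCCCC1(CC2=C(C(=O)OC)C(OCc3ccccc3)=CC(=O)O2)OCCO1 | intermediate
10 | 2-bromo-1,1-diethoxyethane | CCOC(CBr)OCC | starting material
11 | 2-bromo-1,1-bis(benzyloxy)ethane | BrCC(OCc1ccccc1)OCc1ccccc1 | intermediate
12 | 1,1-bis(benzyloxy)ethene | C=C(OCc1ccccc1)OCc1ccccc1 | intermediate
13 | methyl 5,8,8-tris(benzyloxy)-3-oxo-1-[(2-pentyl-1,3-dioxolan-2-yl)methyl]-2-oxabicyclo[2.2.2]oct-5-ene-6-carboxylate (racemic, one enantiomer drawn; formed in situ) | COC(=O)C1=C(OCc2ccccc2)[C@H]3C(=O)O[C@]1(CC4(CCCCC)OCCO4)CC3(OCc5ccccc5)OCc6ccccc6 | intermediate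
14 | methyl 4,4,6-tris(benzyloxy)-2-[(2-pentyl-1,3-dioxolan-2-yl)methyl]cyclohexa-1,5-diene-1-carboxylate (formed in situ) | COC(=O)C1=C(CC2(CCCCC)OCCO2)CC(OCc3ccccc3)(OCc4ccccc4)C=C1OCc5ccccc5 | intermediate
15 | methyl 2,4-bis(benzyloxy)-6-[(2-pentyl-1,3-dioxolan-2-yl)methyl]benzoate | CCCCCC1(Cc2cc(OCc3ccccc3)cc(OCc3ccccc3)c2C(=O)OC)OCCO1 | intermediate
16 | 2,4-bis(benzyloxy)-6-[(2-pentyl-1,3-dioxolan-2-yl)methyl]benzoic acid | CCCCCC1(Cc2cc(OCc3ccccc3)cc(OCc3ccccc3)c2C(=O)O)OCCO1 | intermediate
17 | 2,4-dihydroxy-6-[(2-pentyl-1,3-dioxolan-2-yl)methyl]benzoic acid | CCCCCC1(Cc2cc(O)cc(O)c2C(=O)O)OCCO1 | intermediate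
18 | benzyl 2,4-dihydroxy-6-[(2-pentyl-1,3-dioxolan-2-yl)methyl]benzoate | CCCCCC1(Cc2cc(O)cc(O)c2C(=O)OCc2ccccc2)OCCO1 | intermediate
19 | benzyl 4-({2,4-bis(benzyloxy)-6-[(2-pentyl-1,3-dioxolan-2-yl)methyl]benzoyl}oxy)-2-hydroxy-6-[(2-pentyl-1,3-dioxolan-2-yl)methyl]benzoate | CCCCCC1(Cc2cc(OCc3ccccc3)cc(OCc3ccccc3)c2C(=O)Oc2cc(CC3(CCCCC)OCCO3)c(C(=O)OCc3ccccc3)c(O)c2)OCCO1 | intermediate
20 | benzyl 4-({2,4-bis(benzyloxy)-6-[(2-pentyl-1,3-dioxolan-2-yl)methyl]benzoyl}oxy)-2-methoxy-6-[(2-pentyl-1,3-dioxolan-2-yl)methyl]benzoate | CCCCCC1(Cc2cc(OCc3ccccc3)cc(OCc3ccccc3)c2C(=O)Oc2cc(CC3(CCCCC)OCCO3)c(C(=O)OCc3ccccc3)c(OC)c2)OCCO1 | intermediate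
21 | benzyl 4-{[2,4-bis(benzyloxy)-6-(2-oxoheptyl)benzoyl]oxy}-2-methoxy-6-(2-oxoheptyl)benzoate | CCCCCC(=O)Cc1cc(OCc2ccccc2)cc(OCc2ccccc2)c1C(=O)Oc1cc(CC(=O)CCCCC)c(C(=O)OCc2ccccc2)c(OC)c1 | intermediate
22 | arthonioic acid, 4-{[2,4-dihydroxy-6-(2-oxoheptyl)benzoyl]oxy}-2-methoxy-6-(2-oxoheptyl)benzoic acid | CCCCCC(=O)Cc1cc(O)cc(O)c1C(=O)Oc1cc(CC(=O)CCCCC)c(C(=O)O)c(OC)c1 | target

Total step count: 15. Longest linear sequence: 13 steps (steps 1–5 and 8–15; steps 6 and 7 form the side branch to the ketene acetal).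

Steps most likely to fail

Step 8. The cycloaddition may be too slow on a pyrone deactivated by the C4 donor and crowded at pyrone C6. The ketene acetal could then be consumed first, by thermal benzyl migration, by oligomerisation or by the liberated benzyl alcohol, and the dihydrobenzene may also eliminate incompletely. Fallback: ring A would be assembled by aldol aromatisation of a triketo ester instead of by cycloaddition. It sets out from acid 3, activated as imidazolide 5 as in step 3. The trianion of methyl 3,5-dioxohexanoate (LDA, 3 equiv, THF, −78 to 0 °C) would be acylated at its terminal carbon to give methyl 3,5,7-trioxo-8-(2-pentyl-1,3-dioxolan-2-yl)octanoate F1. Intramolecular aldol condensation of C2 onto the C7 carbonyl with dehydration (aq. KOH, 0 °C to rt, then cold mild acid) should give methyl 2,4-dihydroxy-6-[(2-pentyl-1,3-dioxolan-2-yl)methyl]benzoate F2. Double O-benzylation (BnBr, K2CO3, DMF, 60 °C) comes back to the route at 15.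

Step 12. Acyl transfer from the doubly ortho-substituted O-acylisourea may be slow, allowing rearrangement to the N-acylurea or capture of the activated carboxyl by the neighbouring dioxolane oxygen. Fallback: a preformed, sterically small acylating agent would be combined with a preformed phenoxide. It sets out from 16, which with cyanuric fluoride and pyridine in CH2Cl2 at −10 °C to rt should give the isolable 2,4-bis(benzyloxy)-6-[(2-pentyl-1,3-dioxolan-2-yl)methyl]benzoyl fluoride F3. Reaction of this with 18 and K2CO3 in MeCN at rt, where the more acidic unchelated C4 hydroxyl of 18 is ionised first, comes back to the route at 19.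

Step 13. Etherification of the chelated C2 hydroxyl of ring B may be slow enough that base-mediated cleavage or transacylation of the depside ester competes. Fallback: ring B would be methylated before the coupling, under temporary protection of its C4 hydroxyl. It sets out from 18. Allyl bromide and K2CO3 in acetone at rt should alkylate only the unchelated hydroxyl to give benzyl 2-hydroxy-4-(prop-2-en-1-yloxy)-6-[(2-pentyl-1,3-dioxolan-2-yl)methyl]benzoate F4. Methylation (MeI, K2CO3, DMF, 50 °C) gives benzyl 2-methoxy-4-(prop-2-en-1-yloxy)-6-[(2-pentyl-1,3-dioxolan-2-yl)methyl]benzoate F5. Deallylation with catalytic Pd(PPh3)4 and morpholine in THF gives benzyl 4-hydroxy-2-methoxy-6-[(2-pentyl-1,3-dioxolan-2-yl)methyl]benzoate F6. Esterification of F6 with 16 under the conditions of step 12 comes back to the route at 20.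

Further compounds
F1 | step 8 | methyl 3,5,7-trioxo-8-(2-pentyl-1,3-dioxolan-2-yl)octanoate | COC(=O)CC(=O)CC(=O)CC(=O)CC1(CCCCC)OCCO1
F2 | step 8 | methyl 2,4-dihydroxy-6-[(2-pentyl-1,3-dioxolan-2-yl)methyl]benzoate | CCCCCC1(Cc2cc(O)cc(O)c2C(=O)OC)OCCO1
F3 | step 12 | 2,4-bis(benzyloxy)-6-[(2-pentyl-1,3-dioxolan-2-yl)methyl]benzoyl fluoride | CCCCCC1(Cc2cc(OCc3ccccc3)cc(OCc3ccccc3)c2C(=O)F)OCCO1
F4 | step 13 | benzyl 2-hydroxy-4-(prop-2-en-1-yloxy)-6-[(2-pentyl-1,3-dioxolan-2-yl)methyl]benzoate | CCCCCC1(Cc2cc(OCC=C)cc(O)c2C(=O)OCc2ccccc2)OCCO1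
F5 | step 13 | benzyl 2-methoxy-4-(prop-2-en-1-yloxy)-6-[(2-pentyl-1,3-dioxolan-2-yl)methyl]benzoate | CCCCCC1(Cc2cc(OCC=C)cc(OC)c2C(=O)OCc2ccccc2)OCCO1
F6 | step 13 | benzyl 4-hydroxy-2-methoxy-6-[(2-pentyl-1,3-dioxolan-2-yl)methyl]benzoate | CCCCCC1(Cc2cc(O)cc(OC)c2C(=O)OCc2ccccc2)OCCO1
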